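## The problem

Target 31 is a bis-benzophenone without any stereocentre. Two 2,6-dihydroxy-4-methoxybenzoyl rings (rings B and C) are joined C3 to C3 by one CH2 group; ring B carries at C1 a ketone to ring A (2,4-dihydroxy-6-methylphenyl) and ring C a ketone to ring D (4-hydroxy-2-methoxy-6-methylphenyl). With nothing stereochemical to relay, the task is one of regiochemistry and chemoselectivity. Each ketone carbon lies between four ortho substituents, so acylation under strong acid is unattractive: it invites xanthone closure or deacylation of these 2,2'-dioxygenated benzophenones. The two halves differ only by one O-methyl group (ring D C2–OMe against ring A C2–OH) among six other phenols; since a C2 hydroxyl is chelated to the ketone and is the least reactive one, this difference has to be fixed before the rings are joined. The bridge must link two different halves without homodimers and must form only on rings B and C, although rings A and D are electron-rich phenols too. The polyphenol is sensitive to oxidation under base, and methylene-bridged phloroglucinols can lose or scramble the bridge under strong acid or base, so the closing steps must be mild. The enabling feature is in ring D: C6 (CH3), C1 (ketone carbon) and C2 (OMe) are contiguous, with oxygen at C4. That is the pattern left when a 3-methoxyaryne takes a carbon nucleophile at the distal carbon and an electrophile beside the methoxyl; ring A shows the same pattern with OH for OMe.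

## Retrosynthesis

Target 31 is taken back to its bis(triisopropylsilyl) ether 30, in which only the C4 oxygens of rings A and D are capped. No skeletal bond is cut. The silyl groups keep rings A and D out of the bridging chemistry and leave one buffered fluoride step at the end, which is kinder to the bridge than acid or hydrogenolysis.

In 30 the bond between the bridge CH2 and C3 of ring C is cut. This gives the Mannich base 28 of the left half, a precursor of o-quinone methide 29, and the right half 20. A single one-carbon condensation of both halves would give three dimers statistically; the Mannich route assigns the electrophile and nucleophile roles. The forward step asks that 29 be taken only by ring C of 20. Ring D of 20 has no free phenol, its two open positions flank the bulky silyl ether, and C3 and C5 of ring C are equivalent, so one product is expected.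

Mannich base 28 is cut at the CH2–ring B bond to the left half 27. The aminomethylation must occur on ring B, the only trioxygenated ring with free hydroxyls ortho and para to an open carbon; the open carbons of ring A both flank the silyl ether.

Halves 20 and 27 go back to the methoxymethyl ethers 19 and 26 and then to the carbinols 18 and 25. The crowded diaryl carbon is therefore made as an alcohol and oxidized afterwards. Acetals on rings B and C are chosen because acid removes them while the aryl silyl ethers stay; the acetal on ring A C2 of 26 falls in the same operation.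

The key cut takes two bonds out of carbinol 18: ring D C6–CH3 and ring D C1–carbinol carbon. The precursors are the 2-iodoaryl sulfonate 9, methylmagnesium chloride 14 and aldehyde 13. Cutting only the aryl–carbinol bond would demand a ready-made 1,2,3,5-tetrasubstituted aryl metal; the two-bond cut builds that pattern from a symmetric phloroglucinol core. The forward reaction needs one regiochemical outcome: methyl at the distal aryne carbon and magnesium beside OMe. Carbinol 25 is cut the same way into sulfonate 21, 14 and 13.

Sulfonates 9 and 21 both come from phenol 8, by O-methylation and O-methoxymethylation. The only difference between the two halves of 31 is thus set by alkylating one phenol of a shared intermediate. Phenol 8 comes from the symmetric iododiol 6 by mono-sulfonylation with 7. Diol 6 comes from iodide 5, whose iodine is placed by directed metalation of 3 between its two acetal groups. Compound 3 comes from silyl ether 2 and phloroglucinol 1.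

Aldehyde 13 is cut at the formyl carbon to bis-acetal 11, made from 5-methoxyresorcinol 10. Lithiation between the two acetals gives aryllithium 12, which is formylated.

## Roads not taken

Alternative 1: Here ring A is cut between its ketone-bearing carbon and its methyl-bearing carbon. The aryl tetraketone A1 is folded in aqueous KOH by aldol attack of C2 on the C7 carbonyl, dehydration and enolization, to give benzophenone A2.
- Merits: the hindered diaryl ketone is never made by intermolecular attack at a di-ortho-substituted carbon, because the aryl–carbonyl bond exists before ring A does. Ring A appears with both hydroxyls free, which suits the left half, and no cryogenic organometallic sequence is needed.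
- Weak points: A1 needs polyanion acylation with a hindered 2,6-disubstituted benzoate, and the chain can close in other modes (aldol from the other end, Claisen or pyranone closure). The fold gives ring A only. Ring D would need methylation of the chelated C2 hydroxyl in the presence of the more reactive C4 hydroxyl, which costs protection steps, and the free ring A phenols of A2 would compete in the bridging step.
- Comparison: for the left half alone this road is probably as short as the chosen one. The chosen plan offers in return one manifold for both halves from the shared phenol 8, with the OMe/OH difference and the C4 silyl ether built in before the ring is attached.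

Alternative 2: Here three bonds of ring B are cut. Cyclobutenone A3 and the aryl-substituted ynol ether A4 are heated; ring opening, (2+2) addition, a second ring opening and six-electron closure (Danheiser benzannulation) give the bridged phenol A5.
- Merits: the unsymmetrical diarylmethane is set early with full regiocontrol, so the chemoselectivity question of the late union disappears. In that respect this road is better than the chosen one.
- Weak points: both tetra-ortho-substituted diaryl ketones remain to be made late, on a fully substituted bridged core. One needs acylation of ring B between two oxygens, the other goes through the ring C bromide. Rings A and D are still needed as separate 1,2,3,5-substituted building blocks, and A4 is a base-sensitive ynol ether on a pentasubstituted arene.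
- Comparison: this plan is linear and puts its two hardest C–C bonds at the end. The chosen plan makes them early, twice by the same reaction, and accepts a selective but not fully guaranteed union.

Alternative 3: Here each central ring is cut between its acyl-bearing carbon and the hydroxyl-bearing carbon beside the bridge. Mg(OMe)2 in methanol opens both pyranone rings of the bis-pyranone A6, and each keto ester closes by Claisen condensation to give the tribenzyl ether A7 of the target.
- Merits: both central rings, both hindered ketones, the bridge and both ring methoxyls arrive in one step, and one hydrogenolysis would finish. This is the shortest endgame of all the plans.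
- Weak points: the difficulty moves into A6. It is an unsymmetrical methylene-bridged bis-pyranone with two different aroylmethyl side chains, so the mixed-bridge problem returns at a less nucleophilic stage. Each side chain needs acylation with a hindered benzoate, and the double folding must succeed twice in one molecule against aldol-type closure.
- Comparison: the chosen plan has more steps after its key step. It sets against that two separately checked halves and a bridging step whose partners have clearly different roles.

Key step: step 9

Remark on the chemistry: 31 has no stereocentre; carbinols 18 and 25 are racemic, their one stereocentre is removed by oxidation, and the configuration drawn for them is arbitrary.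

## Route

Step 1
Reactants: 1 phloroglucinol (benzene-1,3,5-triol)
Product: 2 5-(triisopropylsilyloxy)benzene-1,3-diol
Conditions: TIPSCl (1 equiv), imidazole, DMF, 0 °C to rt, 1 in threefold excess
Reagents that add atoms: chlorotriisopropylsilane, CC(C)[Si](Cl)(C(C)C)C(C)C
Why: O-Silylation of a phenol; the three hydroxyls are equivalent, and the excess of cheap, water-soluble 1 should hold back double silylation. The bulky ether later shields both ring positions beside it.

Step 2
Reactants: 2 5-(triisopropylsilyloxy)benzene-1,3-diol
Product: 3 1,3-bis(methoxymethoxy)-5-(triisopropylsilyloxy)benzene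
Conditions: MOMCl, iPr2NEt, CH2Cl2, 0 °C to rt
Reagents that add atoms: chloromethyl methyl ether, COCCl
Why: O-Alkylation of both phenols with an α-chloro ether under amine base; the acetals serve as directing groups for the next step.

Step 3
Reactants: 3 1,3-bis(methoxymethoxy)-5-(triisopropylsilyloxy)benzene
Product: 5 2-iodo-1,3-bis(methoxymethoxy)-5-(triisopropylsilyloxy)benzene, via aryllithium 4 (not isolated)
Conditions: n-BuLi, THF, 0 °C; I2, −78 °C to rt
Reagents that add atoms: iodine, II
Why: Directed ortho-metalation followed by iodinolysis. C2 lies between two chelating acetal oxygens, while the other two ring C–H bonds sit beside the bulky, non-coordinating silyl ether.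

Step 4
Reactants: 5 2-iodo-1,3-bis(methoxymethoxy)-5-(triisopropylsilyloxy)benzene
Product: 6 2-iodo-5-(triisopropylsilyloxy)benzene-1,3-diol
Conditions: HCl, MeOH, rt
Reagents that add atoms: none
Why: Acid-catalysed acetal exchange with methanol removes both methoxymethyl groups. An aryl triisopropylsilyl ether is expected to survive dilute methanolic acid at room temperature.

Step 5
Reactants: 6 2-iodo-5-(triisopropylsilyloxy)benzene-1,3-diol; 7 4-chlorobenzenesulfonyl chloride
Product: 8 3-hydroxy-2-iodo-5-(triisopropylsilyloxy)phenyl 4-chlorobenzenesulfonate
Conditions: 7 (1.0 equiv), Et3N, CH2Cl2, −20 to 0 °C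
Reagents that add atoms: none
Why: O-Sulfonylation of one of two equivalent phenols; one equivalent of 7 at low temperature should favour the mono-sulfonate, whose electron-poorer ring reacts more slowly a second time. Unreacted 6 can be recycled, and this single desymmetrization serves both halves.

Step 6
Reactants: 8 3-hydroxy-2-iodo-5-(triisopropylsilyloxy)phenyl 4-chlorobenzenesulfonate
Product: 9 2-iodo-3-methoxy-5-(triisopropylsilyloxy)phenyl 4-chlorobenzenesulfonate
Conditions: MeI, K2CO3, acetone, rt
Reagents that add atoms: iodomethane, CI
Why: Williamson O-methylation of the one free phenol; the aryl sulfonate and the silyl ether tolerate carbonate in acetone. This fixes the ring D methoxyl.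

Step 7
Reactants: 10 5-methoxyresorcinol (5-methoxybenzene-1,3-diol)
Product: 11 1-methoxy-3,5-bis(methoxymethoxy)benzene
Conditions: MOMCl, iPr2NEt, CH2Cl2, 0 °C to rt
Reagents that add atoms: chloromethyl methyl ether, COCCl
Why: O-Alkylation of both phenols, as in step 2.

Step 8
Reactants: 11 1-methoxy-3,5-bis(methoxymethoxy)benzene
Product: 13 4-methoxy-2,6-bis(methoxymethoxy)benzaldehyde, via aryllithium 12 (not isolated)
Conditions: n-BuLi, TMEDA, THF, 0 °C; DMF, 0 °C to rt; aq NH4Cl
Reagents that add atoms: N,N-dimethylformamide, CN(C)C=O
Why: Directed ortho-metalation at the carbon between the two acetal groups, the best-chelated position, then formylation with a formamide.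

Step 9
Reactants: 9 2-iodo-3-methoxy-5-(triisopropylsilyloxy)phenyl 4-chlorobenzenesulfonate; 14 methylmagnesium chloride; 13 4-methoxy-2,6-bis(methoxymethoxy)benzaldehyde
Product: 18 racemic [2-methoxy-6-methyl-4-(triisopropylsilyloxy)phenyl][4-methoxy-2,6-bis(methoxymethoxy)phenyl]methanol, via 2-magnesioaryl sulfonate 15 (not isolated), via aryne 16 (not isolated), via arylmagnesium chloride 17 (not isolated)
Conditions: iPrMgCl (1.0 equiv), THF, −78 °C; 14 (1.2 equiv), −78 °C to rt; 13 (1.5 equiv), 0 °C to rt; aq NH4Cl
Reagents that add atoms: none
Why: Iodine–magnesium exchange at −78 °C converts 9 into the 2-magnesioaryl sulfonate 15, which on warming expels the magnesium 4-chlorobenzenesulfonate and gives aryne 16, its triple bond lying between the former C–I and C–O carbons. The methoxyl on the adjacent carbon withdraws inductively and distorts the aryne, so MeMgCl attacks the distal carbon and magnesium stays on the carbon beside OMe, where it is chelated (17); the silyloxy group is meta to the attacked carbon and should exert no bias. 1,2-Addition of 17 to aldehyde 13, aided by coordination of magnesium to the acetal oxygens, then gives the alkoxide of 18. The closest known reaction type is aryne generation from 2-magnesiated aryl sulfonates with addition of a Grignard reagent and trapping of the new arylmagnesium by an aldehyde. No ring is closed. The carbinol carbon is the only new stereocentre; nothing controls it, 18 is racemic, and step 10 removes it. The selectivity needed is the regiochemistry of carbomagnesiation, secured by the C3 methoxyl, and the preference of the aryne for MeMgCl, secured by its small size against the di-ortho-substituted species 15 and 17. The MeMgCl left over is consumed by the excess of the cheap aldehyde 13.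

Step 10
Reactants: 18 racemic [2-methoxy-6-methyl-4-(triisopropylsilyloxy)phenyl][4-methoxy-2,6-bis(methoxymethoxy)phenyl]methanol
Product: 19 [2-methoxy-6-methyl-4-(triisopropylsilyloxy)phenyl][4-methoxy-2,6-bis(methoxymethoxy)phenyl]methanone
Conditions: Dess–Martin periodinane, CH2Cl2, rt
Reagents that add atoms: none
Why: Dess–Martin oxidation of a secondary benzhydrol, which tolerates tetra-ortho substitution and leaves acetals and silyl ethers alone; the stereocentre is removed.

Step 11
Reactants: 19 [2-methoxy-6-methyl-4-(triisopropylsilyloxy)phenyl][4-methoxy-2,6-bis(methoxymethoxy)phenyl]methanone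
Product: 20 (2,6-dihydroxy-4-methoxyphenyl)[2-methoxy-6-methyl-4-(triisopropylsilyloxy)phenyl]methanone
Conditions: HCl, MeOH–THF, rt to 40 °C
Reagents that add atoms: none
Why: Acid-catalysed acetal exchange frees the two ring C phenols, which become chelated to the ketone; the aryl silyl ether and both methyl ethers should remain.

Step 12
Reactants: 8 3-hydroxy-2-iodo-5-(triisopropylsilyloxy)phenyl 4-chlorobenzenesulfonate
Product: 21 2-iodo-3-(methoxymethoxy)-5-(triisopropylsilyloxy)phenyl 4-chlorobenzenesulfonate
Conditions: MOMCl, iPr2NEt, CH2Cl2, 0 °C to rt
Reagents that add atoms: chloromethyl methyl ether, COCCl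
Why: O-Alkylation of the one free phenol of the shared intermediate; the acetal stands for the future ring A C2 hydroxyl.

Step 13
Reactants: 21 2-iodo-3-(methoxymethoxy)-5-(triisopropylsilyloxy)phenyl 4-chlorobenzenesulfonate; 14 methylmagnesium chloride; 13 4-methoxy-2,6-bis(methoxymethoxy)benzaldehyde
Product: 25 racemic [2-(methoxymethoxy)-6-methyl-4-(triisopropylsilyloxy)phenyl][4-methoxy-2,6-bis(methoxymethoxy)phenyl]methanol, via 2-magnesioaryl sulfonate 22 (not isolated), via aryne 23 (not isolated), via arylmagnesium chloride 24 (not isolated)
Conditions: iPrMgCl (1.0 equiv), THF, −78 °C; 14 (1.2 equiv), −78 °C to rt; 13 (1.5 equiv), 0 °C to rt; aq NH4Cl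
Reagents that add atoms: none
Why: The same aryne carbomagnesiation and aldehyde trapping as in step 9. The methoxymethoxy group directs like the methoxyl (methyl distal, magnesium beside the oxygen) and chelates the arylmagnesium 24; the carbinol is racemic and is oxidized next.

Step 14
Reactants: 25 racemic [2-(methoxymethoxy)-6-methyl-4-(triisopropylsilyloxy)phenyl][4-methoxy-2,6-bis(methoxymethoxy)phenyl]methanol
Product: 26 [2-(methoxymethoxy)-6-methyl-4-(triisopropylsilyloxy)phenyl][4-methoxy-2,6-bis(methoxymethoxy)phenyl]methanone
Conditions: Dess–Martin periodinane, CH2Cl2, rt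
Reagents that add atoms: none
Why: Dess–Martin oxidation of the hindered benzhydrol, as in step 10.

Step 15
Reactants: 26 [2-(methoxymethoxy)-6-methyl-4-(triisopropylsilyloxy)phenyl][4-methoxy-2,6-bis(methoxymethoxy)phenyl]methanone
Product: 27 (2,6-dihydroxy-4-methoxyphenyl)[2-hydroxy-6-methyl-4-(triisopropylsilyloxy)phenyl]methanone
Conditions: HCl, MeOH–THF, rt to 40 °C
Reagents that add atoms: none
Why: Acid-catalysed acetal exchange removes all three methoxymethyl groups in one operation and leaves the silyl ether on the ring A C4 oxygen.

Step 16
Reactants: 27 (2,6-dihydroxy-4-methoxyphenyl)[2-hydroxy-6-methyl-4-(triisopropylsilyloxy)phenyl]methanone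
Product: 28 {3-[(dimethylamino)methyl]-2,6-dihydroxy-4-methoxyphenyl}[2-hydroxy-6-methyl-4-(triisopropylsilyloxy)phenyl]methanone
Conditions: bis(dimethylamino)methane (1.05 equiv), CH2Cl2, 0 °C to rt
Reagents that add atoms: bis(dimethylamino)methane, CN(C)CN(C)C
Why: Phenol Mannich reaction; the acidic acylphenol releases the iminium ion from the aminal. Ring B is attacked at C3 (equivalent to C5), ortho and para to free hydroxyls, while the open carbons of ring A both flank the bulky silyl ether; one equivalent of aminal limits double aminomethylation.

Step 17
Reactants: 28 {3-[(dimethylamino)methyl]-2,6-dihydroxy-4-methoxyphenyl}[2-hydroxy-6-methyl-4-(triisopropylsilyloxy)phenyl]methanone; 20 (2,6-dihydroxy-4-methoxyphenyl)[2-methoxy-6-methyl-4-(triisopropylsilyloxy)phenyl]methanone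
Product: 30 bis(triisopropylsilyl) ether of the target (silyl groups on the C4 oxygens of rings A and D), via o-quinone methide 29 (not isolated)
Conditions: 20 (3 equiv), 1,4-dioxane, 90 °C, slow addition of 28
Reagents that add atoms: none
Why: Thermal loss of the amine from the ortho-hydroxybenzylamine gives o-quinone methide 29; conjugate addition of ring C of 20 at C3 (equivalent to C5) and re-aromatization form the bridge. This is the Mannich-base route to unsymmetrical methylene-bridged acylphenols. Excess 20 should suppress self-condensation of 28 and double alkylation, and ring D of 20 has no free phenol.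

Step 18
Reactants: 30 bis(triisopropylsilyl) ether of the target
Product: 31 the target, (2,6-dihydroxy-3-{[2,4-dihydroxy-3-(4-hydroxy-2-methoxy-6-methylbenzoyl)-6-methoxyphenyl]methyl}-4-methoxyphenyl)(2,4-dihydroxy-6-methylphenyl)methanone
Conditions: TBAF, AcOH, THF, 0 °C
Reagents that add atoms: none
Why: Fluoride cleavage of both aryl silyl ethers; the acetic acid buffer keeps phenolate concentration low, so oxidation and scission of the bridge should be avoided.

## Compound list

1 | phloroglucinol (benzene-1,3,5-triol) | Oc1cc(O)cc(O)c1 | starting material
2 | 5-(triisopropylsilyloxy)benzene-1,3-diol | Oc1cc(O)cc(O[Si](C(C)C)(C(C)C)C(C)C)c1 | intermediate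
3 | 1,3-bis(methoxymethoxy)-5-(triisopropylsilyloxy)benzene | COCOc1cc(OCOC)cc(O[Si](C(C)C)(C(C)C)C(C)C)c1 | intermediate
4 | [2,6-bis(methoxymethoxy)-4-(triisopropylsilyloxy)phenyl]lithium (formed in the flask) | [Li]c1c(OCOC)cc(O[Si](C(C)C)(C(C)C)C(C)C)cc1OCOC | intermediate
5 | 2-iodo-1,3-bis(methoxymethoxy)-5-(triisopropylsilyloxy)benzene | COCOc1cc(O[Si](C(C)C)(C(C)C)C(C)C)cc(OCOC)c1I | intermediate
6 | 2-iodo-5-(triisopropylsilyloxy)benzene-1,3-diol | Oc1cc(O[Si](C(C)C)(C(C)C)C(C)C)cc(O)c1I | intermediate
7 | 4-chlorobenzenesulfonyl chloride | O=S(=O)(Cl)c1ccc(Cl)cc1 | starting material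
8 | 3-hydroxy-2-iodo-5-(triisopropylsilyloxy)phenyl 4-chlorobenzenesulfonate | Oc1cc(O[Si](C(C)C)(C(C)C)C(C)C)cc(OS(=O)(=O)c2ccc(Cl)cc2)c1I | intermediate
9 | 2-iodo-3-methoxy-5-(triisopropylsilyloxy)phenyl 4-chlorobenzenesulfonate | COc1cc(O[Si](C(C)C)(C(C)C)C(C)C)cc(OS(=O)(=O)c2ccc(Cl)cc2)c1I | intermediate
10 | 5-methoxyresorcinol (5-methoxybenzene-1,3-diol) | COc1cc(O)cc(O)c1 | starting material
11 | 1-methoxy-3,5-bis(methoxymethoxy)benzene | COCOc1cc(OC)cc(OCOC)c1 | intermediate
12 | [4-methoxy-2,6-bis(methoxymethoxy)phenyl]lithium (formed in the flask) | [Li]c1c(OCOC)cc(OC)cc1OCOC | intermediate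
13 | 4-methoxy-2,6-bis(methoxymethoxy)benzaldehyde | COCOc1cc(OC)cc(OCOC)c1C=O | intermediate
14 | methylmagnesium chloride | C[Mg]Cl | starting material
15 | 2-(chloromagnesio)-3-methoxy-5-(triisopropylsilyloxy)phenyl 4-chlorobenzenesulfonate (formed in the flask) | COc1cc(O[Si](C(C)C)(C(C)C)C(C)C)cc(OS(=O)(=O)c2ccc(Cl)cc2)c1[Mg]Cl | intermediate
16 | 3-methoxy-5-(triisopropylsilyloxy)benzyne (formed in the flask) | COC1=CC(O[Si](C(C)C)(C(C)C)C(C)C)=CC#C1 | intermediate
17 | chloro[2-methoxy-6-methyl-4-(triisopropylsilyloxy)phenyl]magnesium (formed in the flask) | COc1cc(O[Si](C(C)C)(C(C)C)C(C)C)cc(C)c1[Mg]Cl | intermediate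
18 | racemic [2-methoxy-6-methyl-4-(triisopropylsilyloxy)phenyl][4-methoxy-2,6-bis(methoxymethoxy)phenyl]methanol (one enantiomer drawn) | COCOc1cc(OC)cc(OCOC)c1[C@@H](O)c1c(C)cc(O[Si](C(C)C)(C(C)C)C(C)C)cc1OC | intermediate
19 | [2-methoxy-6-methyl-4-(triisopropylsilyloxy)phenyl][4-methoxy-2,6-bis(methoxymethoxy)phenyl]methanone | COCOc1cc(OC)cc(OCOC)c1C(=O)c1c(C)cc(O[Si](C(C)C)(C(C)C)C(C)C)cc1OC | intermediate
20 | (2,6-dihydroxy-4-methoxyphenyl)[2-methoxy-6-methyl-4-(triisopropylsilyloxy)phenyl]methanone | COc1cc(O)c(C(=O)c2c(C)cc(O[Si](C(C)C)(C(C)C)C(C)C)cc2OC)c(O)c1 | intermediate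
21 | 2-iodo-3-(methoxymethoxy)-5-(triisopropylsilyloxy)phenyl 4-chlorobenzenesulfonate | COCOc1cc(O[Si](C(C)C)(C(C)C)C(C)C)cc(OS(=O)(=O)c2ccc(Cl)cc2)c1I | intermediate
22 | 2-(chloromagnesio)-3-(methoxymethoxy)-5-(triisopropylsilyloxy)phenyl 4-chlorobenzenesulfonate (formed in the flask) | COCOc1cc(O[Si](C(C)C)(C(C)C)C(C)C)cc(OS(=O)(=O)c2ccc(Cl)cc2)c1[Mg]Cl | intermediate
23 | 3-(methoxymethoxy)-5-(triisopropylsilyloxy)benzyne (formed in the flask) | COCOC1=CC(O[Si](C(C)C)(C(C)C)C(C)C)=CC#C1 | intermediate
24 | chloro[2-(methoxymethoxy)-6-methyl-4-(triisopropylsilyloxy)phenyl]magnesium (formed in the flask) | COCOc1cc(O[Si](C(C)C)(C(C)C)C(C)C)cc(C)c1[Mg]Cl | intermediate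
25 | racemic [2-(methoxymethoxy)-6-methyl-4-(triisopropylsilyloxy)phenyl][4-methoxy-2,6-bis(methoxymethoxy)phenyl]methanol (one enantiomer drawn) | COCOc1cc(OC)cc(OCOC)c1[C@@H](O)c1c(C)cc(O[Si](C(C)C)(C(C)C)C(C)C)cc1OCOC | intermediate
26 | [2-(methoxymethoxy)-6-methyl-4-(triisopropylsilyloxy)phenyl][4-methoxy-2,6-bis(methoxymethoxy)phenyl]methanone | COCOc1cc(OC)cc(OCOC)c1C(=O)c1c(C)cc(O[Si](C(C)C)(C(C)C)C(C)C)cc1OCOC | intermediate
27 | (2,6-dihydroxy-4-methoxyphenyl)[2-hydroxy-6-methyl-4-(triisopropylsilyloxy)phenyl]methanone | COc1cc(O)c(C(=O)c2c(C)cc(O[Si](C(C)C)(C(C)C)C(C)C)cc2O)c(O)c1 | intermediate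
28 | {3-[(dimethylamino)methyl]-2,6-dihydroxy-4-methoxyphenyl}[2-hydroxy-6-methyl-4-(triisopropylsilyloxy)phenyl]methanone | COc1cc(O)c(C(=O)c2c(C)cc(O[Si](C(C)C)(C(C)C)C(C)C)cc2O)c(O)c1CN(C)C | intermediate
29 | 3-hydroxy-2-[2-hydroxy-6-methyl-4-(triisopropylsilyloxy)benzoyl]-5-methoxy-6-methylidenecyclohexa-2,4-dien-1-one (o-quinone methide, formed in the flask) | C=C1C(=O)C(C(=O)c2c(C)cc(O[Si](C(C)C)(C(C)C)C(C)C)cc2O)=C(O)C=C1OC | intermediate
30 | bis(triisopropylsilyl) ether of the target (silyl groups on the C4 oxygens of rings A and D) | COc1cc(O)c(C(=O)c2c(C)cc(O[Si](C(C)C)(C(C)C)C(C)C)cc2O)c(O)c1Cc1c(OC)cc(O)c(C(=O)c2c(C)cc(O[Si](C(C)C)(C(C)C)C(C)C)cc2OC)c1O | intermediate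
31 | (2,6-dihydroxy-3-{[2,4-dihydroxy-3-(4-hydroxy-2-methoxy-6-methylbenzoyl)-6-methoxyphenyl]methyl}-4-methoxyphenyl)(2,4-dihydroxy-6-methylphenyl)methanone | COc1cc(O)c(C(=O)c2c(C)cc(O)cc2O)c(O)c1Cc1c(OC)cc(O)c(C(=O)c2c(C)cc(O)cc2OC)c1O | target

## Step count and risks

Total step count: 18. Longest linear sequence: 12 steps (steps 1 to 5, then 12 to 18).

Least certain steps:

**Step 9 (key step).** The most likely failure is slow 1,2-addition of the di-ortho-substituted arylmagnesium 17 to the di-ortho-substituted aldehyde 13. Then 17 is protonated on work-up while the aldehyde is consumed by residual MeMgCl. A second concern is self-addition of arylmagnesium species to the aryne if methyl capture is slow.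
Fallback: set out from 9 and run the same aryne carbomagnesiation, but quench 17 with DMF, a small electrophile. This gives 2-methoxy-6-methyl-4-(triisopropylsilyloxy)benzaldehyde F1. The more reactive aryllithium 12, made from 11 as in step 8, is then added to F1 at −78 °C. The polarity of the carbinol-forming step is thus reversed, and the route is rejoined at 18.

**Step 13.** The same hazards apply as in step 9. In addition, the larger acetal beside magnesium increases crowding in the addition of 24 to 13.
Fallback: give up the aryne for this half only. Set out from 11 and commercial 2,4-dihydroxy-6-methylbenzaldehyde F2. Silylation of its non-chelated C4 hydroxyl (TIPSCl, imidazole) gives 2-hydroxy-6-methyl-4-(triisopropylsilyloxy)benzaldehyde F3. Alkylation of the chelated hydroxyl (MOMCl, iPr2NEt) gives 2-(methoxymethoxy)-6-methyl-4-(triisopropylsilyloxy)benzaldehyde F4. Addition of aryllithium 12 (from 11) to F4 rejoins the route at 25.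

**Step 17.** Possible failures are self-condensation of 29 with a second molecule of 28 (C5 of its ring B is still nucleophilic), double alkylation of ring C of 20, and partial loss of a silyl ether at 90 °C, which would expose ring A or D.
Fallback: set out from 28 and quaternize the amine with MeI to the {[2,4-dihydroxy-3-(2-hydroxy-6-methyl-4-(triisopropylsilyloxy)benzoyl)-6-methoxyphenyl]methyl}trimethylammonium iodide F5. Treating F5 with K2CO3 in MeCN at room temperature in the presence of excess 20 releases the quinone methide without heating. The route is rejoined at 30.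

**Step 16.** Possible failures are aminomethylation of ring A ortho to its free C2 hydroxyl, or a second aminomethylation at C5 of ring B.
Fallback: reverse the roles of the halves. Set out from 20, whose ring D has no free phenol, and aminomethylate it with the same aminal to {3-[(dimethylamino)methyl]-2,6-dihydroxy-4-methoxyphenyl}[2-methoxy-6-methyl-4-(triisopropylsilyloxy)phenyl]methanone F6. Heating F6 with excess 27 forms the same CH2 bridge and rejoins the route at 30. The selectivity question then moves to the union, where the open carbons of ring A of 27 are flanked by the silyl ether.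

**Step 4.** The acid may cause protodeiodination or migration of iodine on the very electron-rich ring, or slow loss of the silyl ether.
Fallback: set out from 2 and iodinate it directly with I2 and NaHCO3 in aqueous THF at 0 °C. Attack is expected between the two hydroxyls, since the other positions flank the silyl ether. The route is rejoined at 6 without passing through 3 and 5; no new compound is made.

## Further compounds

F1 | step 9 | 2-methoxy-6-methyl-4-(triisopropylsilyloxy)benzaldehyde | COc1cc(O[Si](C(C)C)(C(C)C)C(C)C)cc(C)c1C=O
F2 | step 13 | 2,4-dihydroxy-6-methylbenzaldehyde | Cc1cc(O)cc(O)c1C=O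
F3 | step 13 | 2-hydroxy-6-methyl-4-(triisopropylsilyloxy)benzaldehyde | Cc1cc(O[Si](C(C)C)(C(C)C)C(C)C)cc(O)c1C=O
F4 | step 13 | 2-(methoxymethoxy)-6-methyl-4-(triisopropylsilyloxy)benzaldehyde | COCOc1cc(O[Si](C(C)C)(C(C)C)C(C)C)cc(C)c1C=O
F5 | step 17 | {[2,4-dihydroxy-3-(2-hydroxy-6-methyl-4-(triisopropylsilyloxy)benzoyl)-6-methoxyphenyl]methyl}trimethylammonium iodide | COc1cc(O)c(C(=O)c2c(C)cc(O[Si](C(C)C)(C(C)C)C(C)C)cc2O)c(O)c1C[N+](C)(C)C.[I-]
F6 | step 16 | {3-[(dimethylamino)methyl]-2,6-dihydroxy-4-methoxyphenyl}[2-methoxy-6-methyl-4-(triisopropylsilyloxy)phenyl]methanone | COc1cc(O)c(C(=O)c2c(C)cc(O[Si](C(C)C)(C(C)C)C(C)C)cc2OC)c(O)c1CN(C)C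
F0 | step 4 | none | none
A1 | alternative 1 | 1-[2,6-bis(benzyloxy)-4-methoxyphenyl]octane-1,3,5,7-tetraone | CC(=O)CC(=O)CC(=O)CC(=O)c1c(OCc2ccccc2)cc(OC)cc1OCc1ccccc1
A2 | alternative 1 | [2,6-bis(benzyloxy)-4-methoxyphenyl](2,4-dihydroxy-6-methylphenyl)methanone | COc1cc(OCc2ccccc2)c(C(=O)c2c(C)cc(O)cc2O)c(OCc2ccccc2)c1
A3 | alternative 2 | 3-(methoxymethoxy)cyclobut-2-en-1-one | COCOC1=CC(=O)C1
A4 | alternative 2 | 1-methoxy-3-[3-bromo-6-methoxy-2,4-bis(methoxymethoxy)phenyl]prop-1-yne | COC#CCc1c(OC)cc(OCOC)c(Br)c1OCOC
A5 | alternative 2 | 2-{[3-bromo-6-methoxy-2,4-bis(methoxymethoxy)phenyl]methyl}-3-methoxy-5-(methoxymethoxy)phenol | COCOc1cc(O)c(Cc2c(OC)cc(OCOC)c(Br)c2OCOC)c(OC)c1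
A6 | alternative 3 | 3,3'-methylene-bridged bis(4-methoxy-2-pyranone) carrying at C6 a 2-[2,4-bis(benzyloxy)-6-methylphenyl]-2-oxoethyl group on one ring and a 2-[4-(benzyloxy)-2-methoxy-6-methylphenyl]-2-oxoethyl group on the other | COC1=C(CC2=C(OC)C=C(CC(=O)c3c(C)cc(OCc4ccccc4)cc3OC)OC2=O)C(=O)OC(CC(=O)c2c(C)cc(OCc3ccccc3)cc2OCc2ccccc2)=C1
A7 | alternative 3 | tri-O-benzyl ether of the target (benzyl on both ring A oxygens and on the ring D C4 oxygen) | COc1cc(O)c(C(=O)c2c(C)cc(OCc3ccccc3)cc2OCc2ccccc2)c(O)c1Cc1c(OC)cc(O)c(C(=O)c2c(C)cc(OCc3ccccc3)cc2OC)c1O
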